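## Retrosynthetic overview
1. The target comes from its phenol benzyl ether / 6,7-acetonide. Both groups are removed in one pot at the end.
2. Key cut C8–C8a, which closes the carbocycle (the last ring formed). Both carbons are electrophiles: C8 is an aldehyde carbon and C8a is the MeO-bearing β-carbon of an α-methoxy-γ-pyrone. C8 is inverted to its SmI2 ketyl (a d1 hydroxy-carbanion equivalent), adds 6-endo to C8a, and methoxide leaves. This step sets C8.
3. Cut C4a–C5: a 3-magnesiated pyrone adds to the C2-symmetric dialdehyde made from L-tartrate. The dialdehyde supplies C5–C8, with C6 and C7 from the chiral pool. C5 is set by Felkin–Anh addition.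
4. The pyrone comes from triacetic acid lactone, which already holds O1, C2, C3, C4, C4a, C8a and the first side-chain CH2. It is elaborated by dianion benzylation, C3 iodination and methylation of the lactone oxygen (2-pyrone to 4-pyrone).
5. Ring order: the arene and the pyran ring are bought; the cyclohexene ring is the only ring built.

Assumption: chromone numbering (O1, C2, C3, C4, C4a, C5–C8, C8a) is used for the corresponding atoms of all intermediates, and 1, 3 and 9 are taken as commercial.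

## Route

Step 1
Reactants: 1 3-(benzyloxy)-4-methoxybenzyl alcohol
Product: 2 3-(benzyloxy)-4-methoxybenzyl bromide
Conditions: PBr3 (0.4 equiv), Et2O, 0 °C, 1 h; used without storage
Reagents that add atoms: phosphorus tribromide, BrP(Br)Br
Why: PBr3 bromination (SN2 on the phosphite ester of an activated benzylic alcohol) leaves both aryl ethers untouched and involves no stereocentre.

Step 2
Reactants: 3 4-hydroxy-6-methyl-2H-pyran-2-one (triacetic acid lactone); 2 3-(benzyloxy)-4-methoxybenzyl bromide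
Product: 5 6-[2-(3-benzyloxy-4-methoxyphenyl)ethyl]-4-hydroxy-2H-pyran-2-one, via dilithio dianion of triacetic acid lactone 4 (not isolated)
Conditions: 3 (1.2 equiv), LiN(i-Pr)2 (2.5 equiv, commercial solution), THF, DMPU (2 equiv), −78 to −20 °C; then 2, −78 °C to rt; 1 M HCl
Reagents that add atoms: none
Why: Dianion (vinylogous γ-) alkylation, in which the carbanion formed last (the C6-CH2) is the most nucleophilic site, so the benzylic bromide reacts there and not at O4 or C3; no stereocentre is formed.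

Step 3
Reactants: 5 6-[2-(3-benzyloxy-4-methoxyphenyl)ethyl]-4-hydroxy-2H-pyran-2-one
Product: 6 6-[2-(3-benzyloxy-4-methoxyphenyl)ethyl]-4-hydroxy-3-iodo-2H-pyran-2-one
Conditions: NIS (1.05 equiv), MeCN, 0 °C to rt, dark
Reagents that add atoms: N-iodosuccinimide, O=C1CCC(=O)N1I
Why: Electrophilic iodination of a cyclic β-dicarbonyl enol, where C3 (future C4a) lies between both oxygenated carbons and reacts with NIS without acid, conditions under which the dialkoxyarene is inert.

Step 4
Reactants: 6 6-[2-(3-benzyloxy-4-methoxyphenyl)ethyl]-4-hydroxy-3-iodo-2H-pyran-2-one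
Product: 8 6-[2-(3-benzyloxy-4-methoxyphenyl)ethyl]-3-iodo-2-methoxy-4H-pyran-4-one, via 4-hydroxy-2-methoxypyrylium triflate 7 (not isolated)
Conditions: MeOTf (1.2 equiv), CH2Cl2, 0 °C to rt; aq. NaHCO3 wash
Reagents that add atoms: methyl trifluoromethanesulfonate, COS(=O)(=O)C(F)(F)F
Why: Neutral O-alkylation with a hard methylating agent hits the most basic site of the vinylogous acid (the lactone carbonyl oxygen), and the resulting pyrylium salt loses its O4 proton to give the α-methoxy-γ-pyrone instead of the 4-methoxy-2-pyrone obtained under basic conditions.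

Step 5
Reactants: 9 dimethyl (4R,5R)-2,2-dimethyl-1,3-dioxolane-4,5-dicarboxylate (dimethyl 2,3-O-isopropylidene-L-tartrate)
Product: 11 (4R,5R)-2,2-dimethyl-1,3-dioxolane-4,5-dicarbaldehyde, via bis(diisobutylaluminium hemiacetal) 10 (not isolated)
Conditions: i-Bu2AlH (2.1 equiv), toluene, −78 °C, 2 h; MeOH at −78 °C, aq. potassium sodium tartrate; dried azeotropically with toluene, used crude at once
Reagents that add atoms: none
Why: Partial ester reduction, in which the tetrahedral aluminium hemiacetals persist at −78 °C and collapse to aldehyde only on quench, so the two tartrate stereocentres (future C6 and C7) are carried over unchanged.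

Step 6
Reactants: 8 6-[2-(3-benzyloxy-4-methoxyphenyl)ethyl]-3-iodo-2-methoxy-4H-pyran-4-one; 11 (4R,5R)-2,2-dimethyl-1,3-dioxolane-4,5-dicarbaldehyde
Product: 13 (4R,5S)-5-[(S)-{6-[2-(3-benzyloxy-4-methoxyphenyl)ethyl]-2-methoxy-4-oxo-4H-pyran-3-yl}(hydroxy)methyl]-2,2-dimethyl-1,3-dioxolane-4-carbaldehyde, via 3-pyronylmagnesium chloride 12 (not isolated)
Conditions: 8, i-PrMgCl·LiCl (1.05 equiv), THF, −40 °C, 30 min; cannulated into 11 (3 equiv), THF, −78 to −40 °C; sat. aq. NH4Cl; chromatography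
Reagents that add atoms: none
Why: Iodine–magnesium exchange is faster than attack on the pyrone and is followed by 1,2-addition, where the C2 symmetry of 11 makes both formyl groups equivalent, its excess enforces mono-addition, and non-chelated Felkin–Anh (Cornforth) attack in THF/LiCl sets C5 as S (5,6-anti, which becomes cis in the ring; about 4:1 expected, the epimer being removed by chromatography).

Step 7
Reactants: 13 (4R,5S)-5-[(S)-{6-[2-(3-benzyloxy-4-methoxyphenyl)ethyl]-2-methoxy-4-oxo-4H-pyran-3-yl}(hydroxy)methyl]-2,2-dimethyl-1,3-dioxolane-4-carbaldehyde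
Product: 16 (5S,6S,7S,8S)-2-[2-(3-benzyloxy-4-methoxyphenyl)ethyl]-5,8-dihydroxy-6,7-(isopropylidenedioxy)-5,6,7,8-tetrahydro-4H-chromen-4-one (5,6-cis; 6,7-trans; 7,8-trans), via samarium ketyl 14 (not isolated), via cyclised samarium enolate 15 (not isolated)
Conditions: SmI2 (0.1 M in THF, 2.6 equiv), t-BuOH (2 equiv), THF (0.01 M in 13), −78 to 0 °C; aq. NaHCO3/Na2S2O3
Reagents that add atoms: none
Why: Proposed new method: SmI2 gives one electron to the α-alkoxy aldehyde, so that C8, normally an electrophile, becomes the nucleophilic ketyl 14 (a d1 hydroxy-carbanion equivalent) and attacks the second electrophile C8a (β-carbon of the γ-pyrone, made pyrylium-like by trivalent samarium on O4) in a 6-endo-trig mode, which is favoured because C4a is fully substituted and only this mode gives an α-keto radical that is reduced irreversibly to enolate 15, whose E1cB loss of methoxide (assisted by O1 and much easier than loss of the C5 oxide) restores the pyrone; C8 is set because the trans-acetonide holds O6 and O7 pseudo-equatorial and the bulky O–Sm group, chelated to OMe/O1, takes the pseudo-equatorial site trans to O7; the benzyl ether, the acetonide and the free 5-OH are inert to SmI2; the closest known reaction types are SmI2 ketyl–olefin cyclisations onto β-alkoxyacrylates and enones and SmI2 ketyl–olefin coupling/β-elimination sequences.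

Step 8
Reactants: 16 (5S,6S,7S,8S)-2-[2-(3-benzyloxy-4-methoxyphenyl)ethyl]-5,8-dihydroxy-6,7-(isopropylidenedioxy)-5,6,7,8-tetrahydro-4H-chromen-4-one
Product: 18 (5S,6S,7R,8S)-5,6,7,8-tetrahydroxy-2-[2-(3-hydroxy-4-methoxyphenyl)ethyl]-5,6,7,8-tetrahydro-4H-chromen-4-one (target), via debenzylated acetonide 17 (not isolated)
Conditions: H2 (1 atm), 10 % Pd/C, THF–AcOH–H2O (1:3:1), rt, 3 h; then N2, 40 °C, 4 h, same flask; filter
Reagents that add atoms: none
Why: Hydrogenolysis of the aryl benzyl ether and acid hydrolysis of the strained trans-fused acetonide run in one pot, the γ-pyrone and its C5/C8 carbinols survive 1 atm H2, and weak aqueous AcOH avoids ionisation at C5 or C8, so no stereocentre is touched.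

## Compound list
1 | 3-(benzyloxy)-4-methoxybenzyl alcohol | COc1ccc(CO)cc1OCc1ccccc1 | starting material
2 | 3-(benzyloxy)-4-methoxybenzyl bromide | COc1ccc(CBr)cc1OCc1ccccc1 | intermediate
3 | 4-hydroxy-6-methyl-2H-pyran-2-one (triacetic acid lactone) | Cc1cc(O)cc(=O)o1 | starting material
4 | dilithio dianion of triacetic acid lactone (O4, C6-CH2) | [Li+].[Li+].[CH2-]c1cc([O-])cc(=O)o1 | intermediate (not isolated)
5 | 6-[2-(3-benzyloxy-4-methoxyphenyl)ethyl]-4-hydroxy-2H-pyran-2-one | COc1ccc(CCc2cc(O)cc(=O)o2)cc1OCc1ccccc1 | intermediate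
6 | 6-[2-(3-benzyloxy-4-methoxyphenyl)ethyl]-4-hydroxy-3-iodo-2H-pyran-2-one | O=c1oc(CCc2ccc(OC)c(OCc3ccccc3)c2)cc(O)c1I | intermediate
7 | 6-[2-(3-benzyloxy-4-methoxyphenyl)ethyl]-4-hydroxy-3-iodo-2-methoxypyrylium trifluoromethanesulfonate | COc1[o+]c(CCc2ccc(OC)c(OCc3ccccc3)c2)cc(O)c1I.[O-]S(=O)(=O)C(F)(F)F | intermediate (not isolated)
8 | 6-[2-(3-benzyloxy-4-methoxyphenyl)ethyl]-3-iodo-2-methoxy-4H-pyran-4-one | COc1oc(CCc2ccc(OC)c(OCc3ccccc3)c2)cc(=O)c1I | intermediate
9 | dimethyl (4R,5R)-2,2-dimethyl-1,3-dioxolane-4,5-dicarboxylate | COC(=O)[C@@H]1OC(C)(C)O[C@H]1C(=O)OC | starting material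
10 | bis(diisobutylaluminium hemiacetal) of 9 (hemiacetal carbons undefined) | COC(O[Al](CC(C)C)CC(C)C)[C@@H]1OC(C)(C)O[C@H]1C(OC)O[Al](CC(C)C)CC(C)C | intermediate (not isolated)
11 | (4R,5R)-2,2-dimethyl-1,3-dioxolane-4,5-dicarbaldehyde | O=C[C@@H]1OC(C)(C)O[C@H]1C=O | intermediate
12 | {6-[2-(3-benzyloxy-4-methoxyphenyl)ethyl]-2-methoxy-4-oxo-4H-pyran-3-yl}magnesium chloride, LiCl complex | COc1oc(CCc2ccc(OC)c(OCc3ccccc3)c2)cc(=O)c1[Mg]Cl.[Li+].[Cl-] | intermediate (not isolated)
13 | (4R,5S)-5-[(S)-{6-[2-(3-benzyloxy-4-methoxyphenyl)ethyl]-2-methoxy-4-oxo-4H-pyran-3-yl}(hydroxy)methyl]-2,2-dimethyl-1,3-dioxolane-4-carbaldehyde | COc1oc(CCc2ccc(OC)c(OCc3ccccc3)c2)cc(=O)c1[C@H](O)[C@@H]4OC(C)(C)O[C@H]4C=O | intermediate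
14 | samarium ketyl of 13 (radical at C8, oxide bound to trivalent samarium diiodide) | COc1oc(CCc2ccc(OC)c(OCc3ccccc3)c2)cc(=O)c1[C@H](O)[C@@H]4OC(C)(C)O[C@H]4[CH][O-].[Sm+3].[I-].[I-] | intermediate (not isolated)
15 | cyclised 8a-methoxy-8aH-chromene 4-enolate / 8-alkoxide as its bis(SmI2) salt (C8a transient, undefined) | COc1ccc(CCC2=CC([O-])=C3C(OC)(O2)[C@@H]([O-])[C@@H]4OC(C)(C)O[C@H]4[C@H]3O)cc1OCc1ccccc1.[Sm+3].[I-].[I-].[Sm+3].[I-].[I-] | intermediate (not isolated)
16 | (5S,6S,7S,8S)-2-[2-(3-benzyloxy-4-methoxyphenyl)ethyl]-5,8-dihydroxy-6,7-(isopropylidenedioxy)-5,6,7,8-tetrahydro-4H-chromen-4-one; same spatial arrangement as 18, C7 reads S only because the acetal raises the rank of C6 | COc1ccc(CCc2cc(=O)c3c(o2)[C@@H](O)[C@@H]4OC(C)(C)O[C@H]4[C@H]3O)cc1OCc1ccccc1 | intermediate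
17 | (5S,6S,7S,8S)-5,8-dihydroxy-2-[2-(3-hydroxy-4-methoxyphenyl)ethyl]-6,7-(isopropylidenedioxy)-5,6,7,8-tetrahydro-4H-chromen-4-one | COc1ccc(CCc2cc(=O)c3c(o2)[C@@H](O)[C@@H]4OC(C)(C)O[C@H]4[C@H]3O)cc1O | intermediate (not isolated)
18 | (5S,6S,7R,8S)-5,6,7,8-tetrahydroxy-2-[2-(3-hydroxy-4-methoxyphenyl)ethyl]-5,6,7,8-tetrahydro-4H-chromen-4-one | COc1ccc(CCc2cc(=O)c3c(o2)[C@@H](O)[C@H](O)[C@@H](O)[C@H]3O)cc1O | target

## Step count and risks
Total step count: 8. Longest linear sequence: 7 (steps 1, 2, 3, 4, 6, 7, 8; step 5 is the side branch).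

**Step 7 (most risky).** The acceptor carbon is fully substituted and part of an electron-rich vinylogous carbonate. The ketyl may therefore be reduced to the alcohol or dimerise instead of cyclising.

The fallback sets out from 13 and comes back at 16. It replaces the radical closure by a polar acyl-anion closure plus a redox correction.
- Compound 13 is treated with 2-(pentafluorophenyl)-6,7-dihydro-5H-pyrrolo[2,1-c][1,2,4]triazol-2-ium tetrafluoroborate (20 mol %) and i-Pr2NEt in toluene at rt.
- The Breslow intermediate formed at C8 adds to C8a in a Stetter-type addition–elimination with loss of methoxide. This gives (5S,6S,7R)-2-[2-(3-benzyloxy-4-methoxyphenyl)ethyl]-5-hydroxy-6,7-(isopropylidenedioxy)-6,7-dihydro-5H-chromene-4,8-dione F1.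
- NaBH4/CeCl3·7H2O in MeOH at −78 °C then delivers hydride axially to the half-chair. The 8-OH ends pseudo-equatorial, trans to O7, which is 16.

**Step 6.** The dialdehyde is fragile, mono-addition is statistical, and Felkin–Anh selectivity with a magnesium reagent may be low.

The fallback sets out from 8 and comes back at 13. It makes the C4a–C5 bond by acylation and sets C5 by reduction.
- Compound 8 is magnesiated to 12 as before and added to diester 9 (3 equiv, THF, −40 to 0 °C). The chelated tetrahedral adduct stops at mono-acylation and gives methyl (4R,5R)-5-({6-[2-(3-benzyloxy-4-methoxyphenyl)ethyl]-2-methoxy-4-oxo-4H-pyran-3-yl}carbonyl)-2,2-dimethyl-1,3-dioxolane-4-carboxylate F2.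
- Zn(BH4)2 in Et2O at −30 °C reduces the ketone under Cram-chelate control to the anti alcohol methyl (4R,5S)-5-[(S)-{6-[2-(3-benzyloxy-4-methoxyphenyl)ethyl]-2-methoxy-4-oxo-4H-pyran-3-yl}(hydroxy)methyl]-2,2-dimethyl-1,3-dioxolane-4-carboxylate F3.
- i-Bu2AlH (2.1 equiv, CH2Cl2, −78 °C) takes the ester to the aldehyde 13.

**Step 4.** O4-methylation may compete, and the α-iodo vinylogous acid may lose iodine.

The fallback sets out from 5 and comes back at 8. It builds the α-methoxy-γ-pyrone by ring opening and re-closure instead of by selective alkylation.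
- Mg(OMe)2 in refluxing MeOH opens 5 to methyl 7-(3-benzyloxy-4-methoxyphenyl)-3,5-dioxoheptanoate F4.
- Tf2O in CH2Cl2 at 0 °C cyclodehydrates the diketo ester through its ester oxygen to 6-[2-(3-benzyloxy-4-methoxyphenyl)ethyl]-2-methoxy-4H-pyran-4-one F5.
- NIS in MeCN iodinates the ketene-acetal-like C3 of F5 to give 8.

Further compounds
F1 | step 7 | (5S,6S,7R)-2-[2-(3-benzyloxy-4-methoxyphenyl)ethyl]-5-hydroxy-6,7-(isopropylidenedioxy)-6,7-dihydro-5H-chromene-4,8-dione | COc1ccc(CCc2cc(=O)c3c(o2)C(=O)[C@@H]4OC(C)(C)O[C@H]4[C@H]3O)cc1OCc1ccccc1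
F2 | step 6 | methyl (4R,5R)-5-({6-[2-(3-benzyloxy-4-methoxyphenyl)ethyl]-2-methoxy-4-oxo-4H-pyran-3-yl}carbonyl)-2,2-dimethyl-1,3-dioxolane-4-carboxylate | COc1oc(CCc2ccc(OC)c(OCc3ccccc3)c2)cc(=O)c1C(=O)[C@@H]4OC(C)(C)O[C@H]4C(=O)OC
F3 | step 6 | methyl (4R,5S)-5-[(S)-{6-[2-(3-benzyloxy-4-methoxyphenyl)ethyl]-2-methoxy-4-oxo-4H-pyran-3-yl}(hydroxy)methyl]-2,2-dimethyl-1,3-dioxolane-4-carboxylate | COc1oc(CCc2ccc(OC)c(OCc3ccccc3)c2)cc(=O)c1[C@H](O)[C@@H]4OC(C)(C)O[C@H]4C(=O)OC
F4 | step 4 | methyl 7-(3-benzyloxy-4-methoxyphenyl)-3,5-dioxoheptanoate | COC(=O)CC(=O)CC(=O)CCc1ccc(OC)c(OCc2ccccc2)c1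
F5 | step 4 | 6-[2-(3-benzyloxy-4-methoxyphenyl)ethyl]-2-methoxy-4H-pyran-4-one | COc1cc(=O)cc(CCc2ccc(OC)c(OCc3ccccc3)c2)o1
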